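**Retrosynthetic overview**
1. The thiazine dioxide ring is made last, from hypotaurine and naphthoquinone 25; 25 comes from its hydroquinone dimethyl ether 24 by oxidative demethylation.
2. The seven-membered dienol lactone of 24 is the dehydrated form of an aryl carboxylic acid/aldehyde pair (22), that is, of an aryl ketone cut between C(=O) and its α-carbon. A six-membered aryl ketone ring (19) therefore serves as a temporary ring and is opened by α-hydroxylation and periodate cleavage.
3. Key disconnection: the aryl–C(quaternary) bond, closed by an enantioselective, desymmetrizing 6-exo Heck cyclization of bromo ketone 17. Enabling feature: in ring A (the cyclohexadiene ring) the quaternary C(CH3)(aryl) and the alkene carbon =C(CH3) are the two neighbours of the ring carbon that bears the exocyclic =CH–O, with the two CH2 groups opposite. Ring A is thus a desymmetrized, mirror-symmetric 2,6-dimethylcyclohexa-2,5-dien-1-yl unit, the Birch product of 2,6-dimethylbenzoic acid.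
4. Ketone 17 is assembled from Weinreb amide 9 (aryne–furan Diels–Alder route from 1,2,4,5-tetrabromobenzene) and the Grignard reagent of iodide 14.
5. Ring order: naphthalene (step 1), ring A (dearomatized in step 4), temporary ketone ring (step 8), lactone ring (step 12), quinone (step 13), thiazine (step 14).

Key step: step 8

Assumption (remark on the chemistry): BINAP is used as the enantiomer that selects the alkene leading to the quaternary configuration of the target; the sense of induction is to be established on the first run.

**Step 1**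
Reactants: 1 1,2,4,5-tetrabromobenzene; 2 2-methoxyfuran
Product: 6 6,7-dibromo-4-methoxynaphthalen-1-ol, via 2,4,5-tribromophenyllithium 3 (not isolated), via 4,5-dibromobenzyne 4 (not isolated), via oxa-bridged cycloadduct 5 (not isolated)
Conditions: n-BuLi (1.05 equiv), toluene, −23 °C to rt; then 1 M HCl, THF, rt
Reagents that add atoms: none
Why: Bromine–lithium exchange and loss of LiBr generate the symmetrical aryne 4, whose Diels–Alder cycloaddition with the furan gives the bridged ketal 5, which opens and aromatizes under acid to the 4-methoxy-1-naphthol as the only possible regioisomer (aryne–furan cycloaddition with ring opening).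

**Step 2**
Reactants: 6 6,7-dibromo-4-methoxynaphthalen-1-ol
Product: 7 6,7-dibromo-1,4-dimethoxynaphthalene
Conditions: MeI, K2CO3, acetone, reflux
Reagents that add atoms: iodomethane, CI
Why: Williamson ether synthesis on the naphthoxide protects the oxidation-sensitive naphthol as the hydroquinone dimethyl ether that later masks the quinone.

**Step 3**
Reactants: 7 6,7-dibromo-1,4-dimethoxynaphthalene
Product: 9 3-bromo-N,5,8-trimethoxy-N-methylnaphthalene-2-carboxamide, via arylmagnesium chloride 8 (not isolated)
Conditions: i-PrMgCl·LiCl (1.05 equiv), THF, −15 °C; then ClC(O)N(OMe)Me, −15 °C to rt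
Reagents that add atoms: N-methoxy-N-methylcarbamoyl chloride, CON(C)C(Cl)=O
Why: Bromine–magnesium exchange on one of the two equivalent C–Br bonds gives an ortho-bromoaryl Grignard reagent that is stable below 0 °C and is acylated by the carbamoyl chloride to the Weinreb amide without over-addition.

**Step 4**
Reactants: 10 2,6-dimethylbenzoic acid
Product: 12 2,6-dimethylcyclohexa-2,5-diene-1-carboxylic acid, via dilithium dienediolate 11 (not isolated)
Conditions: Li, NH3(l), THF, −78 °C; then NH4Cl
Reagents that add atoms: none
Why: In the Birch reduction the carboxylate directs reduction to the 1,4-dihydro product with the sp3 carbons at C1 and C4, both methyl groups stay on the alkenes, and kinetic protonation of the dienediolate at C1 keeps the diene skipped.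

**Step 5**
Reactants: 12 2,6-dimethylcyclohexa-2,5-diene-1-carboxylic acid
Product: 13 (2,6-dimethylcyclohexa-2,5-dien-1-yl)methanol
Conditions: LiAlH4, Et2O, 0 °C to rt
Reagents that add atoms: none
Why: Hydride reduction of the carboxylic acid to the primary alcohol leaves the isolated alkenes untouched.

**Step 6**
Reactants: 13 (2,6-dimethylcyclohexa-2,5-dien-1-yl)methanol
Product: 14 6-(iodomethyl)-1,5-dimethylcyclohexa-1,4-diene
Conditions: I2, PPh3, imidazole, CH2Cl2, 0 °C
Reagents that add atoms: iodine, II
Why: Appel-type iodination through the alkoxyphosphonium iodide (SN2 at the primary carbon) runs under neutral conditions that spare the skipped diene.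

**Step 7**
Reactants: 14 6-(iodomethyl)-1,5-dimethylcyclohexa-1,4-diene; 9 3-bromo-N,5,8-trimethoxy-N-methylnaphthalene-2-carboxamide
Product: 17 1-(3-bromo-5,8-dimethoxynaphthalen-2-yl)-2-(2,6-dimethylcyclohexa-2,5-dien-1-yl)ethan-1-one, via Grignard reagent 15 (not isolated), via magnesium hemiaminal chelate 16 (not isolated)
Conditions: Mg, Et2O, rt; then 9, THF, 0 °C; aq. NH4Cl
Reagents that add atoms: none
Why: In this Weinreb ketone synthesis the primary Grignard reagent adds once to the amide to give the stable chelate 16, which releases the ketone only on aqueous work-up, and an alkylmagnesium iodide does not exchange with the aryl bromide at 0 °C.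

**Step 8**
Reactants: 17 1-(3-bromo-5,8-dimethoxynaphthalen-2-yl)-2-(2,6-dimethylcyclohexa-2,5-dien-1-yl)ethan-1-one
Product: 18 (4aS,12bR)-8,11-dimethoxy-4,12b-dimethyl-4a,12b-dihydrotetraphen-6(5H)-one
Conditions: Pd(OAc)2 (10 mol %), BINAP (20 mol %, the antipode that gives 18), Ag2CO3, NMP, 80 °C
Reagents that add atoms: none
Why: Oxidative addition of zerovalent palladium into the C–Br bond and bromide abstraction by silver give a cationic arylpalladium–BINAP complex that binds one of the two enantiotopic C(CH3)=CH alkenes of the mirror-symmetric dienyl unit, inserts it in a syn fashion with the aryl group going to the methyl-bearing carbon, and then undergoes syn β-hydride elimination toward the doubly allylic CH2 group, the only β-hydrogen available because the new carbon is quaternary. The closest known reaction type is the enantioselective desymmetrizing intramolecular Heck cyclization of cyclohexa-2,5-dienes from Birch reduction, which forms benzylic quaternary carbons in six-membered rings. The ring closes in the 6-exo-trig mode and gives the six-membered aryl ketone ring that serves as the temporary ring. The quaternary carbon is set by the chiral ligand through enantiotopic group selection, and the ring-fusion CH centre follows from it, because the two-atom tether can deliver the aryl group only to the face of ring A that carries the tether (cis fusion, 12b-CH3 and 4a-H on the same face). The step needs exo over endo insertion, which the short tether secures, and it needs suppression of palladium hydride re-addition to the new 1,3-diene, which the silver base secures by keeping the complex cationic and scavenging HBr.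

**Step 9**
Reactants: 18 (4aS,12bR)-8,11-dimethoxy-4,12b-dimethyl-4a,12b-dihydrotetraphen-6(5H)-one
Product: 19 (4aS,12bR)-8,11-dimethoxy-4,12b-dimethyl-1,2,4a,12b-tetrahydrotetraphen-6(5H)-one
Conditions: 2-nitrobenzenesulfonyl hydrazide, Et3N, CH2Cl2, rt
Reagents that add atoms: none
Why: Diimide, generated in the flask, transfers H2 in a concerted syn fashion to the cis-disubstituted alkene of the 1,3-diene much faster than to the trisubstituted one and leaves the ketone, the arene and both stereocentres untouched.

**Step 10**
Reactants: 19 (4aS,12bR)-8,11-dimethoxy-4,12b-dimethyl-1,2,4a,12b-tetrahydrotetraphen-6(5H)-one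
Product: 21 (4aS,12bR)-5-hydroxy-8,11-dimethoxy-4,12b-dimethyl-1,2,4a,12b-tetrahydrotetraphen-6(5H)-one (both C5 epimers), via potassium enolate 20 (not isolated)
Conditions: KN(SiMe3)2, THF, −78 °C; then 3-phenyl-2-(phenylsulfonyl)oxaziridine; aq. NH4Cl
Reagents that add atoms: 3-phenyl-2-(phenylsulfonyl)oxaziridine, O=S(=O)(N1OC1c1ccccc1)c1ccccc1
Why: In this enolate hydroxylation with an N-sulfonyloxaziridine the ketone can enolize only toward its CH2 group, and the configuration of the new carbinol carbon is irrelevant because it becomes the aldehyde carbon in step 11.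

**Step 11**
Reactants: 21 (4aS,12bR)-5-hydroxy-8,11-dimethoxy-4,12b-dimethyl-1,2,4a,12b-tetrahydrotetraphen-6(5H)-one
Product: 22 3-[(1R,2S)-2-formyl-1,3-dimethylcyclohex-3-en-1-yl]-5,8-dimethoxynaphthalene-2-carboxylic acid
Conditions: NaIO4, THF/H2O, rt
Reagents that add atoms: water, O
Why: Periodate (Malaprade-type) cleavage of the α-hydroxy ketone gives the aryl carboxylic acid from the carbonyl carbon and the aldehyde from the carbinol carbon and so opens the temporary ring, while the alkene and the aryl ethers are inert.

**Step 12**
Reactants: 22 3-[(1R,2S)-2-formyl-1,3-dimethylcyclohex-3-en-1-yl]-5,8-dimethoxynaphthalene-2-carboxylic acid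
Product: 24 (S)-dienol lactone dimethyl ether, via acyl chloride 23 (not isolated)
Conditions: 1-chloro-N,N,2-trimethylprop-1-en-1-amine, CH2Cl2, 0 °C; then Et3N, DMAP (cat.), CH2Cl2 (high dilution), 0 °C to rt
Reagents that add atoms: none
Why: The acid is converted under neutral conditions into the acyl chloride, and Et3N/DMAP then enolize the α-branched, allylically activated aldehyde toward the ring carbon and promote intramolecular O-acylation (enol ester formation) to the seven-membered dienol lactone, which removes the ring-fusion stereocentre and leaves the quaternary carbon untouched (its descriptor changes from R to S only because the CIP priorities change).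

**Step 13**
Reactants: 24 (S)-dienol lactone dimethyl ether
Product: 25 (S)-naphthoquinone dienol lactone
Conditions: (NH4)2Ce(NO3)6, MeCN/H2O, 0 °C
Reagents that add atoms: water, O
Why: Oxidative demethylation with tetravalent cerium takes place at the 1,4-dimethoxyarene, the most electron-rich site, within minutes at 0 °C, before the acylated dienol can react.

**Step 14**
Reactants: 25 (S)-naphthoquinone dienol lactone; 26 hypotaurine (2-aminoethanesulfinic acid)
Product: 30 CNP0348176.1, via sulfonylhydroquinone 27 (not isolated), via sulfonylquinone 28 (not isolated), via leuco thiazine 29 (not isolated)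
Conditions: EtOH/MeCN/H2O, air, rt
Reagents that add atoms: none
Why: In this thiazine annulation the free sulfinate of the zwitterion should add first (conjugate addition) at the quinone CH β to the more electron-poor carbonyl, the one para-related to the lactone-bearing ring carbon; air reoxidizes the hydroquinone, the amine closes the ring by intramolecular conjugate addition, and a second air oxidation gives the amino sulfonyl quinone with sulfur next to the carbonyl para-related to the quaternary benzylic carbon, as in the target.

**Compound list**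
1 | 1,2,4,5-tetrabromobenzene | Brc1cc(Br)c(Br)cc1Br | starting material
2 | 2-methoxyfuran | COc1ccco1 | starting material
3 | 2,4,5-tribromophenyllithium | [Li]c1cc(Br)c(Br)cc1Br | intermediate
4 | 4,5-dibromobenzyne | BrC1=CC#CC=C1Br | intermediate
5 | 6,7-dibromo-1-methoxy-1,4-dihydro-1,4-epoxynaphthalene (racemic) | COC12OC(C=C1)c1cc(Br)c(Br)cc12 | intermediate
6 | 6,7-dibromo-4-methoxynaphthalen-1-ol | COc1ccc(O)c2cc(Br)c(Br)cc12 | intermediate
7 | 6,7-dibromo-1,4-dimethoxynaphthalene | COc1ccc(OC)c2cc(Br)c(Br)cc12 | intermediate
8 | (3-bromo-5,8-dimethoxynaphthalen-2-yl)magnesium chloride | COc1ccc(OC)c2cc([Mg]Cl)c(Br)cc12 | intermediate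
9 | 3-bromo-N,5,8-trimethoxy-N-methylnaphthalene-2-carboxamide | CON(C)C(=O)c1cc2c(OC)ccc(OC)c2cc1Br | intermediate
10 | 2,6-dimethylbenzoic acid | Cc1cccc(C)c1C(O)=O | starting material
11 | dilithium (2,6-dimethylcyclohexa-2,5-dien-1-ylidene)methanediolate | [Li+].[Li+].CC1=CCC=C(C)C1=C([O-])[O-] | intermediate
12 | 2,6-dimethylcyclohexa-2,5-diene-1-carboxylic acid | CC1=CCC=C(C)C1C(O)=O | intermediate
13 | (2,6-dimethylcyclohexa-2,5-dien-1-yl)methanol | CC1=CCC=C(C)C1CO | intermediate
14 | 6-(iodomethyl)-1,5-dimethylcyclohexa-1,4-diene | CC1=CCC=C(C)C1CI | intermediate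
15 | [(2,6-dimethylcyclohexa-2,5-dien-1-yl)methyl]magnesium iodide | CC1=CCC=C(C)C1C[Mg]I | intermediate
16 | magnesium hemiaminal chelate (tetrahedral adduct of 15 and 9) | CON(C)C(O[Mg]I)(CC1C(C)=CCC=C1C)c1cc2c(OC)ccc(OC)c2cc1Br | intermediate
17 | 1-(3-bromo-5,8-dimethoxynaphthalen-2-yl)-2-(2,6-dimethylcyclohexa-2,5-dien-1-yl)ethan-1-one | CC1=CCC=C(C)C1CC(=O)c1cc2c(OC)ccc(OC)c2cc1Br | intermediate
18 | (4aS,12bR)-8,11-dimethoxy-4,12b-dimethyl-4a,12b-dihydrotetraphen-6(5H)-one (cis-fused) | CC1=CC=C[C@]2(C)[C@H]1CC(=O)c1cc3c(cc12)c(OC)ccc3OC | intermediate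
19 | (4aS,12bR)-8,11-dimethoxy-4,12b-dimethyl-1,2,4a,12b-tetrahydrotetraphen-6(5H)-one | CC1=CCC[C@]2(C)[C@H]1CC(=O)c1cc3c(cc12)c(OC)ccc3OC | intermediate
20 | potassium enolate of 19 | [K+].CC1=CCC[C@]2(C)[C@H]1C=C([O-])c1cc3c(cc12)c(OC)ccc3OC | intermediate
21 | (4aS,12bR)-5-hydroxy-8,11-dimethoxy-4,12b-dimethyl-1,2,4a,12b-tetrahydrotetraphen-6(5H)-one (both C5 epimers) | CC1=CCC[C@]2(C)[C@H]1C(O)C(=O)c1cc3c(cc12)c(OC)ccc3OC | intermediate
22 | 3-[(1R,2S)-2-formyl-1,3-dimethylcyclohex-3-en-1-yl]-5,8-dimethoxynaphthalene-2-carboxylic acid | CC1=CCC[C@](C)([C@H]1C=O)c1cc2c(OC)ccc(OC)c2cc1C(O)=O | intermediate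
23 | 3-[(1R,2S)-2-formyl-1,3-dimethylcyclohex-3-en-1-yl]-5,8-dimethoxynaphthalene-2-carbonyl chloride | CC1=CCC[C@](C)([C@H]1C=O)c1cc2c(OC)ccc(OC)c2cc1C(Cl)=O | intermediate
24 | (S)-dienol lactone dimethyl ether: seven-membered aryl C(=O)–O–CH=C lactone fused to ring A and to the 5,8-dimethoxynaphthalene (hydroquinone dimethyl ether of 25) | CC1=CCC[C@]2(C)C1=COC(=O)c1cc3c(cc12)c(OC)ccc3OC | intermediate
25 | (S)-naphthoquinone dienol lactone (the target without the thiazine dioxide ring) | CC1=CCC[C@]2(C)C1=COC(=O)c1cc3c(cc12)C(=O)C=CC3=O | intermediate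
26 | hypotaurine (2-aminoethanesulfinic acid) | NCCS(O)=O | starting material
27 | (2-aminoethyl)sulfonyl hydroquinone adduct of 25 (sulfur next to the C–OH para-related to the quaternary benzylic carbon) | CC1=CCC[C@]2(C)C1=COC(=O)c1cc3c(cc12)c(O)cc(c3O)S(=O)(=O)CCN | intermediate
28 | (2-aminoethyl)sulfonyl quinone | CC1=CCC[C@]2(C)C1=COC(=O)c1cc3c(cc12)C(=O)C=C(C3=O)S(=O)(=O)CCN | intermediate
29 | hydroquinone (leuco) form of 30 | CC1=CCC[C@]2(C)C1=COC(=O)c1cc3c(cc12)c(O)c4NCCS(=O)(=O)c4c3O | intermediate
30 | CNP0348176.1, (S)-configured quaternary carbon | CC1=CCC[C@]2(C)C1=COC(=O)c1cc3c(cc12)C(=O)C1=C(C3=O)S(=O)(=O)CCN1 | target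

**Step count and risks**
Total step count: 14. Longest linear sequence: 11 steps (steps 4 to 14 from 10; the branch from 1 through steps 1 to 3 and 7 to 14 is equally long).

Steps most likely to fail:

1. Step 8. The ligand may not differentiate the two enantiotopic ring alkenes well enough, and palladium hydride may isomerize the skipped diene or dehydrogenate it to an arene. The fallback sets out from 17 and comes back at 18. Corey–Bakshi–Shibata reduction of 17 ((S)-Me-CBS oxazaborolidine, BH3·SMe2) gives (R)-1-(3-bromo-5,8-dimethoxynaphthalen-2-yl)-2-(2,6-dimethylcyclohexa-2,5-dien-1-yl)ethan-1-ol F1, and silylation (TBSCl, imidazole) gives its tert-butyldimethylsilyl ether F2. A Heck cyclization with an achiral catalyst (Pd(OAc)2, PPh3, Ag2CO3) is then steered by the carbinol centre: the bulky silyloxy group takes the pseudo-equatorial position in the six-membered transition state and selects one of the two, now diastereotopic, alkenes to give the silyloxy tetracycle F3. Bu4NF gives the alcohol F4, and Dess–Martin oxidation returns ketone 18. The CBS catalyst enantiomer is chosen so that the carbinol configuration leads to the quaternary configuration of 18; the (R)-carbinol is drawn.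

2. Step 12. Intermolecular acylation, and base-induced migration of the ring alkene into conjugation with the aldehyde, may compete with the medium-ring O-acylation. The fallback sets out from 22 and comes back at 24. Under acid catalysis 22 closes reversibly to the seven-membered hydroxy lactone (pseudo-acid) F5; TsOH (cat.) in benzene with azeotropic removal of water dehydrates it through the acyloxycarbenium ion, with loss of the allylic ring-fusion proton, to 24.

3. Step 14. Nitrogen-first conjugate addition would lead to the regioisomeric thiazine, and the free amine may open the enol lactone. The fallback sets out from 25 and comes back at 28. Sodium 2-[(tert-butoxycarbonyl)amino]ethanesulfinate, which can react only through sulfur, adds to 25 to give the N-Boc sulfonyl hydroquinone F6; Ag2O oxidizes it to the N-Boc sulfonyl quinone F7; CF3CO2H removes the carbamate and neutralization (NaHCO3) liberates amine 28, which closes and is oxidized by air to 29 and 30 as in step 14.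

**Further compounds**
F1 | step 8 | (R)-1-(3-bromo-5,8-dimethoxynaphthalen-2-yl)-2-(2,6-dimethylcyclohexa-2,5-dien-1-yl)ethan-1-ol | O[C@H](CC1C(C)=CCC=C1C)c1cc2c(OC)ccc(OC)c2cc1Br
F2 | step 8 | tert-butyldimethylsilyl ether of F1 | CC(C)(C)[Si](C)(C)O[C@H](CC1C(C)=CCC=C1C)c1cc2c(OC)ccc(OC)c2cc1Br
F3 | step 8 | (4aS,6R,12bR)-6-[(tert-butyldimethylsilyl)oxy]-8,11-dimethoxy-4,12b-dimethyl-4a,5,6,12b-tetrahydrotetraphene | CC1=CC=C[C@]2(C)[C@H]1C[C@@H](O[Si](C)(C)C(C)(C)C)c1cc3c(cc12)c(OC)ccc3OC
F4 | step 8 | (4aS,6R,12bR)-8,11-dimethoxy-4,12b-dimethyl-4a,5,6,12b-tetrahydrotetraphen-6-ol | CC1=CC=C[C@]2(C)[C@H]1C[C@@H](O)c1cc3c(cc12)c(OC)ccc3OC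
F5 | step 12 | seven-membered hydroxy lactone (pseudo-acid form of 22, both hemiacetal epimers) | CC1=CCC[C@]2(C)[C@H]1C(O)OC(=O)c1cc3c(cc12)c(OC)ccc3OC
F6 | step 14 | N-Boc (2-aminoethyl)sulfonyl hydroquinone adduct of 25 | CC1=CCC[C@]2(C)C1=COC(=O)c1cc3c(cc12)c(O)cc(c3O)S(=O)(=O)CCNC(=O)OC(C)(C)C
F7 | step 14 | N-Boc (2-aminoethyl)sulfonyl quinone | CC1=CCC[C@]2(C)C1=COC(=O)c1cc3c(cc12)C(=O)C=C(C3=O)S(=O)(=O)CCNC(=O)OC(C)(C)C
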